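(The runs come from a simulation from invented constants; noise was put on by code.)

Thursday's flask holds less initiator (42 mM) than stray impurity (52 mM), yet its monomer keeps entering chains, so you cannot reckon its chains by subtraction, and the average length asked for hangs on that count.

common to all: free monomer 1.7 M; stray impurity 52 mM

| run | transfer agent | protic impurity | initiator | remark | time |
|---|---|---|---|---|---|
| Thursday's | 0.017 M | 0.85 M | 42 mM | the very flask that is asked about, followed so far |  |
| Monday's | 0.017 M | 0.85 M | 84 mM | run made earlier |  |
| flask | 0.0170 M | 0.850 M | 42 mM |  | 4.0 h |

Thursday's run (percent of the free monomer charged)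

| time / min | monomer in chains / % | free monomer / % |
|---|---|---|
| 2.50 | 1.5 | 76.4 |
| 4.00 | 0 | 68.5 |
| 6.00 | 1.6 | 62.0 |
| 10.0 | 2.6 | 55.1 |
| 20.0 | 4.0 | 46.8 |
| 30.0 | 6.0 | 44.2 |

Monday's run (percent of the free monomer charged)

| time / h | monomer in chains / % | free monomer / % |
|---|---|---|
| 0.250 | 9.9 | 44.6 |
| 0.833 | 19.8 | 30.0 |
| 1.33 | 26.0 | 23.9 |
| 2.00 | 30.9 | 17.9 |
| 3.00 | 37.2 | 12.0 |
| 4.00 | 40.9 | 9.2 |

(standard deviation of a reading: 0.5 percentage points)

- the average divides the monomer in chains by the number of chains begun, living and dead together
- the earlier runs do not show the number of chains; that part of a forecast is a guess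

- whether the average number of monomer units in a chain (chains begun, living or dead) reaches 20 by 4.0 h (no / yes)
- average number of monomer units in a chain (chains begun, living or dead) at 4.0 h

Counting every initiator as a chain ignores the stray impurity, while counting the loss one for one leaves Thursday's flask no chains at all, which the readings deny. Monday's flask gives a better foothold: if the stray impurity is the limiting reagent there, at least 32.0 mM of initiator survives. So compare how fast each flask feeds its chains over an early stretch, as gain in chains per hour over mean free monomer:

k(Monday) = 0.455 h⁻¹

k(Thursday) = 0.205 h⁻¹

ratio = 2.22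

If an end grows equally fast in both flasks and transfer agent begins no chains, the ratio divides Monday's floor:

ends = (c(initiator) − c(stray impurity), Monday) / ratio = 14.4 mM

I carry this end count, the chains begun in Thursday's flask. The objection is that Thursday's gain of 3.4 percentage points rests on readings with a scatter of 0.5 points, and that Monday's figure is a floor only if the stray impurity is the limiting reagent there. So test the margin. Scaling Monday's later fall of free monomer by the ratio, from Thursday's last reading, puts about 0.413 M in chains at 4.0 h, so my length is 28.7. A length of 20 allows 20.6 mM of chains, more than the end count. I commit to yes, with that margin as the risk.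

The forecast says no and 6.7, on its own grounds: “Chains begun are guessed at 42 mM”, plus some from transfer. That differs from my count.

The flask gives yes, with an average of 26.4 at 4.0 h.

    free monomer + initiator → living end + monomer in chains (k = 0.00376 M⁻¹ s⁻¹)
    free monomer + living end → monomer in chains + living end, rate k2*[living end]*[free monomer] (k = 0.00425 M⁻¹ s⁻¹)
    living end + transfer agent → dead chain (kL = 0.00522 M⁻¹ s⁻¹)
    initiator + stray impurity → spent initiator (k = 0.311 M⁻¹ s⁻¹)
    protic impurity + free monomer → quenched substrate (k = 0.00271 M⁻¹ s⁻¹)

At the charged amounts of Thursday's flask, stray impurity removes initiator at 58.2 h⁻¹ per unit of initiator, faster than free monomer starts chains at 23.0 h⁻¹. At 4.00 h Thursday's flask holds 0.0280 M of spent initiator against 14.0 mM of living end and dead chain together, beside the end count of 14.4 mM, and 21.8% in chains over that end count gives 25.6 units per chain.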